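**Retrosynthetic overview**

1. Numbering: ring C1 (CMe2), C2 (C=O), C3, C4, C5 (C(OH)Me), C6 (CH); chain C7–C11, with C9 the chain carbinol and C11 on the aryl ether oxygen. The C11–O(aryl) bond is made last by Mitsunobu coupling of umbelliferone with a keto triol.
2. Feature the strategy rests on: the C2 ketone and the C5 tertiary carbinol lie 1,4 across the only carbocycle (C1–C6), the pattern of an opened peroxide bridge. This leads back to singlet-oxygen [4+2] addition across C2/C5 of a 1,5,5-trimethyl-6-alkylcyclohexa-1,3-diene followed by Kornblum–DeLaMare opening; the leftover C3=C4 alkene is hydrogenated.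
3. The diene comes from the ring alkene of the α-ionone skeleton (C1–C9 with four methyls and the C6 centre): allylic oxidation at C3, kinetic C2=C3 dienyl triflate, palladium/formate reduction.
4. C9 (R) is set before the ring work: Horner–Wadsworth–Emmons at the C9 ketone, Sharpless epoxidation, Red-Al opening. The finished C9/C11 diol passes through the key step as an acetonide.
5. Ring order: the carbocycle and C6 are bought as racemic α-ionone and resolved to the (S) series; the acetonide ring (step 12) and the peroxide bridge (step 16) are temporary; the coumarin is bought. No carbocycle is closed.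

Key step: step 16

Assumption: the α-ionol 4-nitrobenzoate that crystallises in step 2 is taken to be the racemic (6S*,9R*) diastereomer, so the lipase-derived (9R)-acetate carries the (6S) ring. If it is the (6R*,9R*) one, the unreacted (6S,9S)-alcohol of step 4 is oxidised in step 6 instead and step 5 is dropped.

Remark on design: the chain terminus is carried as the acetonide of the finished diol, so that after the key step no reagent has to tell the C2 ketone or the C5 carbinol from chain functionality.

Remark on descriptors: C6 is never touched after the resolution. Its descriptor reads S in the ene, enone and ketone compounds and R in the dienolate, triflate and diene only because the CIP ranking of its two ring neighbours changes.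

**Route**

Step 1
Reactants: 1 racemic α-ionone
Product: 2 α-ionol as all four stereoisomers
Conditions: NaBH4, CeCl3·7H2O, MeOH, 0 °C
Reagents that add atoms: none
Why: Luche 1,2-reduction of the enone; the remote ring centre gives no useful induction, so both racemic C9 epimers are expected.

Step 2
Reactants: 2 α-ionol as all four stereoisomers
Product: 3 racemic (6S*,9R*)-α-ionyl 4-nitrobenzoate
Conditions: 4-O2NC6H4COCl, pyridine, DMAP (cat.), CH2Cl2, 0 °C to rt; fractional crystallisation from hexane
Reagents that add atoms: 4-nitrobenzoyl chloride, O=C(Cl)c1ccc(cc1)[N+](=O)[O-]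
Why: Acylation with an acid chloride turns the oily alcohols into crystalline esters, so that one racemic diastereomer can be enriched by crystallisation; no stereocentre is formed.

Step 3
Reactants: 3 racemic (6S*,9R*)-α-ionyl 4-nitrobenzoate
Product: 4 racemic (6S*,9R*)-α-ionol
Conditions: KOH, MeOH/H2O, rt
Reagents that add atoms: none
Why: Ester saponification by acyl–oxygen cleavage leaves both stereocentres untouched.

Step 4
Reactants: 4 racemic (6S*,9R*)-α-ionol
Product: 5 (6S,9R)-α-ionyl acetate
Conditions: lipase PS (Burkholderia cepacia), vinyl acetate, tBuOMe, rt, to about half conversion; chromatography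
Reagents that add atoms: vinyl acetate, CC(=O)OC=C
Why: Lipase kinetic resolution by transesterification: the enzyme should acylate the (9R) carbinol (Kazlauskas rule), and because the relative configuration is fixed in 4 this also sorts the ring centre; the (6R,9S)-alcohol stays unreacted and is removed.

Step 5
Reactants: 5 (6S,9R)-α-ionyl acetate
Product: 6 (6S,9R)-α-ionol
Conditions: K2CO3 (cat.), MeOH, rt
Reagents that add atoms: none
Why: Base-catalysed transesterification to methanol (Zemplén-type deacetylation) frees the alcohol without touching C6.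

Step 6
Reactants: 6 (6S,9R)-α-ionol
Product: 7 (S)-α-ionone
Conditions: MnO2, CH2Cl2, rt
Reagents that add atoms: none
Why: MnO2 oxidation of an allylic alcohol under neutral conditions leaves the doubly allylic C6–H alone; the C9 centre has served as resolution handle and is removed.

Step 7
Reactants: 7 (S)-α-ionone
Product: 8 (S)-dihydro-α-ionone
Conditions: [(Ph3P)CuH]6, H2O, degassed THF, rt
Reagents that add atoms: none
Why: Stryker conjugate reduction: copper hydride adds 1,4 to the enone only, the isolated trisubstituted ring alkene is inert, and the neutral medium avoids γ-deprotonation at C6.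

Step 8
Reactants: 8 (S)-dihydro-α-ionone
Product: 9 ethyl (2E)-3-methyl-5-[(1S)-2,6,6-trimethylcyclohex-2-en-1-yl]pent-2-enoate
Conditions: (EtO)2P(O)CH2CO2Et, NaH, THF, 0 to 50 °C; chromatography to remove the Z isomer
Reagents that add atoms: triethyl phosphonoacetate, CCOC(=O)CP(=O)(OCC)OCC
Why: Horner–Wadsworth–Emmons olefination of a methyl ketone, which should favour the E enoate (larger chain trans to the ester); the minor Z isomer is separated because it would give the wrong C9 configuration later.

Step 9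
Reactants: 9 ethyl (2E)-3-methyl-5-[(1S)-2,6,6-trimethylcyclohex-2-en-1-yl]pent-2-enoate
Product: 10 (2E)-3-methyl-5-[(1S)-2,6,6-trimethylcyclohex-2-en-1-yl]pent-2-en-1-ol
Conditions: iBu2AlH, CH2Cl2, −78 °C; Rochelle salt work-up
Reagents that add atoms: none
Why: 1,2-Reduction of the unsaturated ester by diisobutylaluminium hydride gives the E allylic alcohol with the alkene geometry unchanged.

Step 10
Reactants: 10 (2E)-3-methyl-5-[(1S)-2,6,6-trimethylcyclohex-2-en-1-yl]pent-2-en-1-ol
Product: 11 [(2R,3R)-3-methyl-3-{2-[(1S)-2,6,6-trimethylcyclohex-2-en-1-yl]ethyl}oxiran-2-yl]methanol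
Conditions: Ti(OiPr)4 (cat.), D-(−)-diethyl tartrate (cat.), tBuOOH, 4 Å molecular sieves, CH2Cl2, −20 °C
Reagents that add atoms: tert-butyl hydroperoxide, CC(C)(C)OO
Why: Sharpless asymmetric epoxidation under catalyst control: D-(−)-tartrate gives the (2R,3R)-epoxide in the geraniol series, which fixes C9 as R, and the non-allylic ring alkene is not epoxidised by the titanium peroxide complex.

Step 11
Reactants: 11 [(2R,3R)-3-methyl-3-{2-[(1S)-2,6,6-trimethylcyclohex-2-en-1-yl]ethyl}oxiran-2-yl]methanol
Product: 12 (3R)-3-methyl-5-[(1S)-2,6,6-trimethylcyclohex-2-en-1-yl]pentane-1,3-diol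
Conditions: NaAlH2(OCH2CH2OMe)2, THF, 0 °C to rt
Reagents that add atoms: none
Why: Red-Al opening of a 2,3-epoxy alcohol: the aluminate bound at the primary oxygen delivers hydride to C10, giving the 1,3-diol and leaving the C9–O bond and its configuration intact.

Step 12
Reactants: 12 (3R)-3-methyl-5-[(1S)-2,6,6-trimethylcyclohex-2-en-1-yl]pentane-1,3-diol
Product: 13 (4R)-2,2,4-trimethyl-4-{2-[(1S)-2,6,6-trimethylcyclohex-2-en-1-yl]ethyl}-1,3-dioxane
Conditions: 2-methoxypropene, PPTS (cat.), CH2Cl2, 0 °C
Reagents that add atoms: 2-methoxypropene, COC(C)=C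
Why: Acid-catalysed acetonide formation from the enol ether masks both the primary and the tertiary hydroxyl in one ring that tolerates oxidant, amide base, palladium and singlet oxygen.

Step 13
Reactants: 13 (4R)-2,2,4-trimethyl-4-{2-[(1S)-2,6,6-trimethylcyclohex-2-en-1-yl]ethyl}-1,3-dioxane
Product: 14 (4S)-3,5,5-trimethyl-4-{2-[(4R)-2,2,4-trimethyl-1,3-dioxan-4-yl]ethyl}cyclohex-2-en-1-one
Conditions: CrO3, 3,5-dimethylpyrazole, CH2Cl2, −20 °C
Reagents that add atoms: chromium trioxide, O=[Cr](=O)=O
Why: Allylic oxidation by the hexavalent chromium–pyrazole complex: C3 is the only unhindered allylic methylene, and oxygenation at either end of the C3–C4–C5 allyl unit converges on the C3 enone conjugated to C4=C5.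

Step 14
Reactants: 14 (4S)-3,5,5-trimethyl-4-{2-[(4R)-2,2,4-trimethyl-1,3-dioxan-4-yl]ethyl}cyclohex-2-en-1-one
Product: 16 (4R)-3,3,5-trimethyl-4-{2-[(4R)-2,2,4-trimethyl-1,3-dioxan-4-yl]ethyl}cyclohexa-1,5-dien-1-yl trifluoromethanesulfonate, via lithium dienolate 15 (not isolated)
Conditions: LiN(iPr)2, THF, −78 °C (enone added to the base); then N-(5-chloropyridin-2-yl)bis(trifluoromethanesulfonyl)imide, −78 to 0 °C
Reagents that add atoms: Comins' reagent, FC(F)(F)S(=O)(=O)N(c1ccc(Cl)cn1)S(=O)(=O)C(F)(F)F
Why: Kinetic α′-deprotonation of the cyclohexenone at C2 (as with isophorone) gives the cross-conjugated dienolate, which is triflated on oxygen; low temperature and inverse addition keep out the thermodynamic dienolate through C6 that would erase the stereocentre.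

Step 15
Reactants: 16 (4R)-3,3,5-trimethyl-4-{2-[(4R)-2,2,4-trimethyl-1,3-dioxan-4-yl]ethyl}cyclohexa-1,5-dien-1-yl trifluoromethanesulfonate
Product: 17 (4R)-2,2,4-trimethyl-4-{2-[(1R)-2,6,6-trimethylcyclohexa-2,4-dien-1-yl]ethyl}-1,3-dioxane
Conditions: Pd(OAc)2 (cat.), PPh3, HCO2H, Bu3N, DMF, 40 °C; used at once
Reagents that add atoms: none
Why: Palladium-catalysed formate reduction of an enol triflate: zerovalent palladium inserts into the C–O bond, formate loses CO2 to give the palladium hydride, and reductive elimination puts hydrogen on C3 without moving either double bond.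

Step 16
Reactants: 17 (4R)-2,2,4-trimethyl-4-{2-[(1R)-2,6,6-trimethylcyclohexa-2,4-dien-1-yl]ethyl}-1,3-dioxane
Product: 19 (4S,5S)-4-hydroxy-4,6,6-trimethyl-5-{2-[(4R)-2,2,4-trimethyl-1,3-dioxan-4-yl]ethyl}cyclohex-2-en-1-one, via endoperoxide 18 (not isolated)
Conditions: O2, tetraphenylporphyrin (cat.), visible light, CH2Cl2, −20 °C; then Et3N, 0 °C to rt
Reagents that add atoms: oxygen, O=O
Why: Sensitised singlet oxygen adds suprafacially across C2 and C5 of the s-cis diene in a [4+2] cycloaddition to give the 2,3-dioxabicyclo[2.2.2]oct-5-ene 18; triethylamine then removes the only bridgehead hydrogen, at C2, and the O–O bond breaks in a Kornblum–DeLaMare fragmentation, so that C2 becomes the carbonyl and the C5 oxygen the tertiary alkoxide. The closest known reaction type is the photooxygenation of 1,3-cyclohexadienes followed by amine-induced Kornblum–DeLaMare rearrangement to 4-hydroxycyclohex-2-enones. No carbocycle is closed: the only ring formed is the peroxide bridge, made by the concerted [4+2] addition and opened again in the same flask, leaving the C2–O and C5–O bonds. The one new stereocentre, C5, is set by C6: on the face of the chain a pseudoaxial carbon substituent (the chain itself or, in the other half-chair, a C1 methyl) always lies over a diene terminus, whereas the opposite face offers a conformer with only the C6 hydrogen pseudoaxial, so oxygen should enter trans to the chain. The step needs this facial selectivity, [4+2] in preference to ene reaction (favoured by the cisoid ring diene) and a single direction of fragmentation (assured because C5 carries a methyl group and no hydrogen).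

Step 17
Reactants: 19 (4S,5S)-4-hydroxy-4,6,6-trimethyl-5-{2-[(4R)-2,2,4-trimethyl-1,3-dioxan-4-yl]ethyl}cyclohex-2-en-1-one
Product: 20 (3S,4S)-4-hydroxy-2,2,4-trimethyl-3-{2-[(4R)-2,2,4-trimethyl-1,3-dioxan-4-yl]ethyl}cyclohexan-1-one
Conditions: H2 (1 atm), 10% Pd/C, EtOAc, rt
Reagents that add atoms: none
Why: Catalytic hydrogenation of the disubstituted enone alkene in a neutral solvent; no stereocentre is formed or touched and the acetonide is stable.

Step 18
Reactants: 20 (3S,4S)-4-hydroxy-2,2,4-trimethyl-3-{2-[(4R)-2,2,4-trimethyl-1,3-dioxan-4-yl]ethyl}cyclohexan-1-one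
Product: 21 (3S,4S)-3-[(3R)-3,5-dihydroxy-3-methylpentyl]-4-hydroxy-2,2,4-trimethylcyclohexan-1-one
Conditions: AcOH/THF/H2O, 40 °C
Reagents that add atoms: none
Why: Acid-catalysed acetal hydrolysis: the crowded 2,2,4,4-substituted dioxane should open in mild aqueous acetic acid, which both tertiary carbinols tolerate.

Step 19
Reactants: 21 (3S,4S)-3-[(3R)-3,5-dihydroxy-3-methylpentyl]-4-hydroxy-2,2,4-trimethylcyclohexan-1-one; 22 umbelliferone
Product: 23 7-{[(3R)-3-hydroxy-5-[(1S,6S)-6-hydroxy-2,2,6-trimethyl-3-oxocyclohexyl]-3-methylpentyl]oxy}-2H-chromen-2-one (target)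
Conditions: PPh3, diisopropyl azodicarboxylate, THF, 0 °C to rt
Reagents that add atoms: none
Why: Mitsunobu etherification: only the primary alcohol forms an alkoxyphosphonium ion that the acidic phenol can displace, while the two tertiary alcohols and the ketone do not react.

**Compound list**

1 | racemic α-ionone, (3E)-4-(2,6,6-trimethylcyclohex-2-en-1-yl)but-3-en-2-one | CC(=O)/C=C/C1C(C)=CCCC1(C)C | starting material
2 | α-ionol, (3E)-4-(2,6,6-trimethylcyclohex-2-en-1-yl)but-3-en-2-ol, all four stereoisomers | CC(O)/C=C/C1C(C)=CCCC1(C)C | intermediate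
3 | racemic (6S*,9R*)-α-ionyl 4-nitrobenzoate, (2R,3E)-4-[(1S)-2,6,6-trimethylcyclohex-2-en-1-yl]but-3-en-2-yl 4-nitrobenzoate and its enantiomer | CC1(C)CCC=C(C)[C@H]1/C=C/[C@@H](C)OC(=O)c1ccc(cc1)[N+](=O)[O-].CC1(C)CCC=C(C)[C@@H]1/C=C/[C@H](C)OC(=O)c1ccc(cc1)[N+](=O)[O-] | intermediate
4 | racemic (6S*,9R*)-α-ionol, (2R,3E)-4-[(1S)-2,6,6-trimethylcyclohex-2-en-1-yl]but-3-en-2-ol and its enantiomer | CC1(C)CCC=C(C)[C@H]1/C=C/[C@@H](C)O.CC1(C)CCC=C(C)[C@@H]1/C=C/[C@H](C)O | intermediate
5 | (6S,9R)-α-ionyl acetate, (2R,3E)-4-[(1S)-2,6,6-trimethylcyclohex-2-en-1-yl]but-3-en-2-yl acetate | CC1(C)CCC=C(C)[C@H]1/C=C/[C@@H](C)OC(C)=O | intermediate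
6 | (6S,9R)-α-ionol, (2R,3E)-4-[(1S)-2,6,6-trimethylcyclohex-2-en-1-yl]but-3-en-2-ol | CC1(C)CCC=C(C)[C@H]1/C=C/[C@@H](C)O | intermediate
7 | (S)-α-ionone, (3E)-4-[(1S)-2,6,6-trimethylcyclohex-2-en-1-yl]but-3-en-2-one | CC1(C)CCC=C(C)[C@H]1/C=C/C(C)=O | intermediate
8 | (S)-dihydro-α-ionone, 4-[(1S)-2,6,6-trimethylcyclohex-2-en-1-yl]butan-2-one | CC1(C)CCC=C(C)[C@H]1CCC(C)=O | intermediate
9 | ethyl (2E)-3-methyl-5-[(1S)-2,6,6-trimethylcyclohex-2-en-1-yl]pent-2-enoate | CC1(C)CCC=C(C)[C@H]1CC/C(C)=C/C(=O)OCC | intermediate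
10 | (2E)-3-methyl-5-[(1S)-2,6,6-trimethylcyclohex-2-en-1-yl]pent-2-en-1-ol | CC1(C)CCC=C(C)[C@H]1CC/C(C)=C/CO | intermediate
11 | [(2R,3R)-3-methyl-3-{2-[(1S)-2,6,6-trimethylcyclohex-2-en-1-yl]ethyl}oxiran-2-yl]methanol | CC1(C)CCC=C(C)[C@H]1CC[C@@]2(C)O[C@@H]2CO | intermediate
12 | (3R)-3-methyl-5-[(1S)-2,6,6-trimethylcyclohex-2-en-1-yl]pentane-1,3-diol | CC1(C)CCC=C(C)[C@H]1CC[C@@](C)(O)CCO | intermediate
13 | (4R)-2,2,4-trimethyl-4-{2-[(1S)-2,6,6-trimethylcyclohex-2-en-1-yl]ethyl}-1,3-dioxane | CC1(C)CCC=C(C)[C@H]1CC[C@@]2(C)OC(C)(C)OCC2 | intermediate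
14 | (4S)-3,5,5-trimethyl-4-{2-[(4R)-2,2,4-trimethyl-1,3-dioxan-4-yl]ethyl}cyclohex-2-en-1-one | CC1(C)CC(=O)C=C(C)[C@H]1CC[C@@]2(C)OC(C)(C)OCC2 | intermediate
15 | lithium (4R)-3,3,5-trimethyl-4-{2-[(4R)-2,2,4-trimethyl-1,3-dioxan-4-yl]ethyl}cyclohexa-1,5-dien-1-olate (cross-conjugated dienolate) | CC1(C)C=C([O-])C=C(C)[C@H]1CC[C@@]2(C)OC(C)(C)OCC2.[Li+] | intermediate
16 | (4R)-3,3,5-trimethyl-4-{2-[(4R)-2,2,4-trimethyl-1,3-dioxan-4-yl]ethyl}cyclohexa-1,5-dien-1-yl trifluoromethanesulfonate | CC1(C)C=C(OS(=O)(=O)C(F)(F)F)C=C(C)[C@H]1CC[C@@]2(C)OC(C)(C)OCC2 | intermediate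
17 | (4R)-2,2,4-trimethyl-4-{2-[(1R)-2,6,6-trimethylcyclohexa-2,4-dien-1-yl]ethyl}-1,3-dioxane (key-step precursor) | CC1(C)C=CC=C(C)[C@H]1CC[C@@]2(C)OC(C)(C)OCC2 | intermediate
18 | (4R)-2,2,4-trimethyl-4-{2-[(1S,4R,7S)-1,8,8-trimethyl-2,3-dioxabicyclo[2.2.2]oct-5-en-7-yl]ethyl}-1,3-dioxane (peroxide bridge trans to the chain) | CC1(C)[C@H]2C=C[C@](C)(OO2)[C@H]1CC[C@@]3(C)OC(C)(C)OCC3 | intermediate
19 | (4S,5S)-4-hydroxy-4,6,6-trimethyl-5-{2-[(4R)-2,2,4-trimethyl-1,3-dioxan-4-yl]ethyl}cyclohex-2-en-1-one (key-step product) | CC1(C)C(=O)C=C[C@](C)(O)[C@H]1CC[C@@]2(C)OC(C)(C)OCC2 | intermediate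
20 | (3S,4S)-4-hydroxy-2,2,4-trimethyl-3-{2-[(4R)-2,2,4-trimethyl-1,3-dioxan-4-yl]ethyl}cyclohexan-1-one | CC1(C)C(=O)CC[C@](C)(O)[C@H]1CC[C@@]2(C)OC(C)(C)OCC2 | intermediate
21 | (3S,4S)-3-[(3R)-3,5-dihydroxy-3-methylpentyl]-4-hydroxy-2,2,4-trimethylcyclohexan-1-one | CC1(C)C(=O)CC[C@](C)(O)[C@H]1CC[C@@](C)(O)CCO | intermediate
22 | umbelliferone, 7-hydroxy-2H-chromen-2-one | Oc1ccc2ccc(=O)oc2c1 | starting material
23 | 7-{[(3R)-3-hydroxy-5-[(1S,6S)-6-hydroxy-2,2,6-trimethyl-3-oxocyclohexyl]-3-methylpentyl]oxy}-2H-chromen-2-one | CC1(C)C(=O)CC[C@](C)(O)[C@H]1CC[C@@](C)(O)CCOc1ccc2ccc(=O)oc2c1 | target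

**Step count**

Total: 19 steps. Longest linear sequence: 19 steps, from 1; umbelliferone 22 enters in step 19.

**Steps most likely to fail**

1. Step 16. What may go wrong: poor facial selectivity in the oxygen addition (each diene face carries one C1 methyl), ene-type hydroperoxidation at the C5 methyl, or slow base-induced opening at the hindered C2 bridgehead that lets thermal rearrangement of the peroxide compete. Fallback, setting out from 14 and returning at 19: the C5–O bond is made by conjugate addition next to the stereocentre instead of by cycloaddition. Enone 14 is epoxidised with alkaline hydrogen peroxide (H2O2, NaOH, MeOH, 10 °C; Weitz–Scheffer), where hydroperoxide attacks C5 and should enter trans to the C6 chain, to give the epoxy ketone F1. Wharton transposition (N2H4·H2O, AcOH cat., MeOH, rt) moves the functionality to give the tertiary allylic alcohol F2, with C5–OH and a C3=C4 alkene. Riley oxidation (SeO2 cat., tBuOOH, CH2Cl2) of the C2 methylene, the only allylic C–H position, gives the ene-diol F3, whose secondary allylic alcohol is oxidised with MnO2 to 19.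

2. Step 14. What may go wrong: loss of kinetic control in the enolisation, where proton exchange between the α′-enolate and unreacted enone gives the extended dienolate through C6, scrambling that centre and leading to isomeric triflates. Fallback, setting out from 14 and returning at 17 (16 is bypassed): a Shapiro reaction. Condensation of 14 with 4-methylbenzenesulfonohydrazide (EtOH, rt) gives the tosylhydrazone F4. With excess LiN(iPr)2 (THF, −78 to 0 °C) the hydrazone anion is deprotonated at the C2 methylene, loses sulfinate and nitrogen, and the resulting C3 vinyllithium is quenched with water to give diene 17; no free enone is present to relay protons to C6.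

3. Step 2. What may go wrong: co-crystallisation of the two racemic diastereomers, so that the lipase in step 4 no longer separates the ring enantiomers. Fallback, setting out from 1 and returning at 6: C9 is set first by reagent control. Corey–Bakshi–Shibata reduction of racemic 1 ((S)-2-methyl-CBS-oxazaborolidine, catecholborane, toluene, −78 °C) should give (9R)-α-ionol as its two C6 epimers F5. Their 4-nitrobenzoates are then a pair of enantiopure diastereomers, from which the (6S,9R)-4-nitrobenzoate F6 is isolated by crystallisation or preparative HPLC and saponified (KOH, MeOH/H2O) to 6.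

**Further compounds**

F1 | step 16 | epoxy ketone: C4–C5 oxirane of 14 with the oxirane oxygen trans to the C6 chain, 4,4,6-trimethyl-5-{2-[(4R)-2,2,4-trimethyl-1,3-dioxan-4-yl]ethyl}-7-oxabicyclo[4.1.0]heptan-2-one | CC1(C)CC(=O)[C@@H]2O[C@]2(C)[C@H]1CC[C@@]3(C)OC(C)(C)OCC3
F2 | step 16 | (1S,6S)-1,5,5-trimethyl-6-{2-[(4R)-2,2,4-trimethyl-1,3-dioxan-4-yl]ethyl}cyclohex-2-en-1-ol | CC1(C)CC=C[C@](C)(O)[C@H]1CC[C@@]2(C)OC(C)(C)OCC2
F3 | step 16 | (1S,6S)-1,5,5-trimethyl-6-{2-[(4R)-2,2,4-trimethyl-1,3-dioxan-4-yl]ethyl}cyclohex-2-ene-1,4-diol, configuration at the secondary carbinol not fixed | CC1(C)C(O)C=C[C@](C)(O)[C@H]1CC[C@@]2(C)OC(C)(C)OCC2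
F4 | step 14 | 4-methyl-N'-[(4S)-3,5,5-trimethyl-4-{2-[(4R)-2,2,4-trimethyl-1,3-dioxan-4-yl]ethyl}cyclohex-2-en-1-ylidene]benzenesulfonohydrazide | CC1(C)CC(=NNS(=O)(=O)c2ccc(C)cc2)C=C(C)[C@H]1CC[C@@]3(C)OC(C)(C)OCC3
F5 | step 2 | (9R)-α-ionol as both C6 epimers, (2R,3E)-4-(2,6,6-trimethylcyclohex-2-en-1-yl)but-3-en-2-ol | CC1(C)CCC=C(C)C1/C=C/[C@@H](C)O
F6 | step 2 | (2R,3E)-4-[(1S)-2,6,6-trimethylcyclohex-2-en-1-yl]but-3-en-2-yl 4-nitrobenzoate, single enantiomer | CC1(C)CCC=C(C)[C@H]1/C=C/[C@@H](C)OC(=O)c1ccc(cc1)[N+](=O)[O-]
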